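## The problem

The target 14 is a depside: two benzene rings joined by a single aryl ester between the C1' carboxyl of the chlorinated ring A and the C4 oxygen of ring B, and it has no stereocentre, so every difficulty is one of regiochemistry and chemoselectivity. Ring B is methyl orsellinate 11, which can be bought; the only demand on it is acylation at the 4-hydroxyl while the 2-hydroxyl, hydrogen-bonded to the ester, stays free. Ring A is the real task: a pentasubstituted benzene with C(=O) at C1', OH at C2', Cl at C3', OCH3 at C4', the lone hydrogen at C5' and CH3 at C6'. Chlorine must sit at C3' and not at the equally activated C5', and the C2' oxygen must end free while the C4' oxygen stays methylated. Three groups limit the choice of reagents: the depside ester is an activated aryl ester that will not survive hydroxide or alkoxide, the aryl chloride rules out hydrogenolytic deprotection, and a free ortho-hydroxy acid of ring A decarboxylates easily. The feature that opens the route is that CH3 (C6') and the carboxyl carbon (C1') sit on neighbouring ring carbons with oxygen at C2' next to C1', which is the pattern left when a nucleophile and then an electrophile add across a 3-alkoxybenzyne. Because C3'–Cl is flanked by oxygen on both sides, the aryne precursor can be the mirror-symmetric bromide 4 with both oxygens as methyl ethers.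

## Retrosynthesis

**14 to 13 (O–CH3 at C2').** The last bond cut is the methyl–oxygen bond of the C2' ether, so the free ortho-hydroxyl appears only after the ester is in place. This order is preferred to coupling a free salicylic acid, which invites self-condensation and decarboxylation. A methyl ether is preferred to a benzyl ether because the chlorine would not survive hydrogenolysis. The precursor 13 differs from 14 by one methyl group. The forward step must cleave one of two aryl methyl ethers; the one at C2' is singled out because it alone can form a six-membered chelate with the depside carbonyl and a boron Lewis acid.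

**13 to 10 and 11 (acyl C–O bond of the depside).** Cutting the ester between C1'(=O) and O4 of ring B gives the acid 10 and commercial 11, which splits the molecule into its two aromatic halves. No other cut is as convergent. The forward reaction must activate a 2,6-disubstituted benzoic acid and deliver it to the 4-hydroxyl of 11 only. Activation through the mixed trifluoroacetic anhydride 12, which reacts with acylium character, suits hindered electron-rich acids. The hydrogen-bonded 2-hydroxyl of 11 is a much weaker nucleophile.

**10 to 4, 5 and 6 (C6'–CH3 and C1'–CO2H).** Both carbon substituents of ring A are removed at once. This leads back to the symmetric bromide 4, methyllithium 5 and carbon dioxide 6 by way of the lithiated bromide 7, the aryne 8 and the aryllithium 9. The alternatives are stepwise electrophilic substitutions on a chlorinated orcinol ether, or building the ring from acyclic pieces. The aryne cut forms the two adjacent C–C bonds in one flask, and the orientation is dictated by the methoxy group beside the triple bond. The precursor 4 has only two ring hydrogens and they are equivalent, so only one aryne can form. The forward reaction needs deprotonation to be faster than bromine–lithium exchange, addition of 5 at the aryne carbon remote from oxygen, and capture of 9 by 6 before it does anything else.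

**4 to 3, then to 1 and 2 (C–Br, then C–B).** The bromine of 4 sits meta to both methoxy groups, a position electrophilic bromination of 1 cannot reach. The C–Br bond is therefore traced to the C–B bond of boronate 3, and that to a C–H bond of commercial 1 and diboron 2. Sterically governed iridium-catalysed borylation attacks the only C–H of 1 that has no ortho substituent, which is exactly C5. Copper-mediated bromodeboronation then exchanges boron for bromine at the same carbon.

## Roads not taken

Alternative 1: The cut runs through ring A at C1'–C2' and C5'–C6', so the ring is assembled on the finished ester linkage. The dienophile is methyl 4-(but-2-ynoyloxy)-2-[(tert-butyldimethylsilyl)oxy]-6-methylbenzoate A1, the acylated and silylated derivative of 11. The ynoate A1 would be heated with the chlorinated vinylketene acetal 2-chloro-1,3-dimethoxy-1-(trimethylsilyloxy)buta-1,3-diene A2. After the [4+2] addition, loss of the acetal methoxy group and of silicon on acidic work-up would aromatise the new ring and give the ring B silyl ether A3 of the target. One desilylation would then take A3 to 14.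
- Merits: the route is convergent, the C2' hydroxyl arrives free, and no ether has to be cleaved on a finished depside. The orientation follows from the polarisation of both partners, with the nucleophilic CH2 terminus of A2 bonding to the methyl-bearing β-carbon of A1.
- Weak points: a β-methyl ynoate such as A1 is a sluggish dienophile. The chlorine at C2 of A2 and the fully substituted C1 lower both its reactivity and its s-cis population. At the temperatures then required the ketene acetal can attack the activated aryl ester carbonyl or transfer silicon instead of cycloadding. A2 is hydrolytically fragile and needs about three steps to make. Ring B needs a protection and a deprotection.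
- Comparison: its longest linear sequence would be shorter (about four steps against five) and it avoids the late selective demethylation; both are real advantages. The chosen plan sets against this a key step whose orientation rests on two well-understood effects and whose components 4, 5 and 6 are robust. Alternative 1 depends entirely on an untested cycloaddition between a hindered diene and a hindered dienophile.

Alternative 2: Here ring B is cut at C1–C6 and C2–C3. The 4-aroyloxy-6-methyl-2-pyrone A4, which carries the acyl group of 10 on the pyrone 4-oxygen, would react with methyl 3-(pinacolboryl)propiolate A5. Thermal [4+2] cycloaddition and cycloreversion with loss of carbon dioxide 6 would give the arylboronate A6. Oxidation of the C–B bond of A6 to the C2 hydroxyl would give 13, and the same ortho-demethylation as in the chosen route would follow.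
- Merits: the ring B 2-hydroxyl is masked as boron, so the question of which hydroxyl of ring B is acylated never arises. Cycloadditions of 2-pyrones with alkynylboronates are an established benzannulation.
- Weak points: the key step builds a ring that can be bought as 11, and acid 10 is still required, so the ring A problem is untouched. The temperatures such cycloadditions need threaten the vinylogous anhydride linkage of A4 through acyl migration. The orientation of the ester and boron termini of A5 relative to the pyrone methyl is not secured by any strong bias. Two further steps follow the key step.
- Comparison: this road is longer than the chosen one in every count. Its single advantage is certainty about the acylation site, which the chosen plan obtains without extra steps from the hydrogen bond in 11.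

Alternative 3: Ring A is cut at C3'–C4' and C1'–C6'. 4-Chloro-1-methoxy-1,3-bis(trimethylsilyloxy)buta-1,3-diene A7 and 4,4-dimethoxybut-3-en-2-one A8 would combine under TiCl4. Conjugate addition of the chlorinated terminus of A7 to A8, aldol closure at the ketone and dehydration would give methyl 3-chloro-2-hydroxy-4-methoxy-6-methylbenzoate A9.
- Merits: the whole substitution pattern of ring A is written in one step from acyclic pieces. Chlorine is fixed, the C2' hydroxyl is free and the C4' oxygen is methylated from the start, so two methyl ethers never have to be told apart. Formal [3+3] cyclisations of 1,3-bis(silyloxy)dienes are a known way to salicylates, and the route to A9 is as short as the chosen route to 10.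
- Weak points: A9 is a methyl ester flanked by OH and CH3. Its saponification needs forcing base, under which ortho-hydroxybenzoic acids of this kind decarboxylate readily. The free hydroxyl must then be protected or tolerated in the coupling with 11. The chlorine-bearing terminus of A7 is both less nucleophilic and more hindered than that of an unchlorinated bis(silyloxy)diene.
- Comparison: this road is at least as direct as the chosen one for the ring A pattern, and it is better in needing no selective demethylation. The chosen plan sets against it that the aryne sequence delivers the free acid 10 directly from 6, already O-protected for coupling. Its end game is therefore two steps and never exposes a decarboxylation-prone acid to hot base.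

Key step: step 3

Assumption: lithium 2,2,6,6-tetramethylpiperidide is used as a preformed THF solution, so the free amine is the only spent form it leaves.

## Route

Step 1
Reactants: 1 2-chloro-1,3-dimethoxybenzene; 2 bis(pinacolato)diboron
Product: 3 2-(4-chloro-3,5-dimethoxyphenyl)-4,4,5,5-tetramethyl-1,3,2-dioxaborolane
Conditions: [Ir(OMe)(cod)]2 (1.5 mol %), 4,4'-di-tert-butyl-2,2'-bipyridine (3 mol %), 2 (1.0 equiv), THF, 80 °C
Reagents that add atoms: none
Why: Iridium-catalysed aromatic C–H borylation is governed by sterics; C5 is the only C–H of 1 without an ortho substituent, so boron should enter there alone, and the hindered C–Cl bond is not touched.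

Step 2
Reactants: 3 2-(4-chloro-3,5-dimethoxyphenyl)-4,4,5,5-tetramethyl-1,3,2-dioxaborolane
Product: 4 5-bromo-2-chloro-1,3-dimethoxybenzene
Conditions: CuBr2 (3 equiv), MeOH/H2O (1:1), 80 °C
Reagents that add atoms: CuBr2, Br[Cu]Br
Why: Copper-mediated bromodeboronation of an aryl pinacolboronate (aryl transfer to divalent copper, then C–Br bond formation) places bromine at the carbon that carried boron, a position electrophilic bromination of 1 could not reach.

Step 3
Reactants: 4 5-bromo-2-chloro-1,3-dimethoxybenzene; 5 methyllithium; 6 carbon dioxide
Product: 10 3-chloro-2,4-dimethoxy-6-methylbenzoic acid, via (6-bromo-3-chloro-2,4-dimethoxyphenyl)lithium 7 (not isolated), via 4-chloro-3,5-dimethoxybenzyne 8 (not isolated), via (3-chloro-2,4-dimethoxy-6-methylphenyl)lithium 9 (not isolated)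
Conditions: lithium 2,2,6,6-tetramethylpiperidide (LiTMP, 1.3 equiv), CH3Li (3 equiv), THF, −78 → −40 °C, 4 added slowly; then cannulated into excess CO2 in THF, −78 °C → rt; aq HCl
Reagents that add atoms: none
Why: This is an aryne three-component coupling (ortho-deprotonation with elimination, carbolithiation, carboxylation), the known behaviour of 3-haloanisoles, which give 3-methoxybenzynes and then 2-lithioanisoles with organolithiums. LiTMP removes one of the two equivalent hydrogens of 4 that lie between Br and OCH3, and the ortho-bromoaryllithium 7 loses LiBr to give the single possible aryne 8. Methyllithium 5 adds to the aryne carbon remote from the neighbouring methoxy group (future C6'), because the inductively withdrawing oxygen distorts the aryne so that this carbon is the more electrophilic one and the developing carbanion sits next to oxygen, where Li–O chelation also holds it; the hydrogen on the other flank exerts no counter-bias. The resulting aryllithium 9 has no ortho halogen and does not eliminate to a second aryne at this temperature, and carbon dioxide 6 captures it at C1' to give 10 after acidification. No ring is closed and no stereocentre is formed. The step needs deprotonation to outrun bromine–lithium exchange (secured by the non-nucleophilic amide base and the sluggish exchange of CH3Li with aryl bromides at −78 °C), a single aryne (secured by the mirror symmetry of 4) and an inert chlorine (it has no ortho hydrogen and lies between two methoxy groups). Slow addition of 4 to an excess of 5 keeps the aryne concentration low so that 9 does not add to 8, and the inverse quench into excess CO2 protects the hindered lithium carboxylate from attack by 5.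

Step 4
Reactants: 10 3-chloro-2,4-dimethoxy-6-methylbenzoic acid; 11 methyl 2,4-dihydroxy-6-methylbenzoate (methyl orsellinate)
Product: 13 methyl 4-[(3-chloro-2,4-dimethoxy-6-methylbenzoyl)oxy]-2-hydroxy-6-methylbenzoate, via 3-chloro-2,4-dimethoxy-6-methylbenzoic trifluoroacetic anhydride 12 (not isolated)
Conditions: trifluoroacetic anhydride (2.5 equiv), toluene, rt; aq NaHCO3 work-up
Reagents that add atoms: none
Why: Trifluoroacetic anhydride-mediated esterification through the mixed anhydride 12 is a standard activation for 2,6-disubstituted electron-rich benzoic acids in depside synthesis; the 4-hydroxyl of 11 should react alone because the 2-hydroxyl is hindered and held in a hydrogen bond to the ester carbonyl, and any aryl trifluoroacetate formed is cleaved on bicarbonate work-up.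

Step 5
Reactants: 13 methyl 4-[(3-chloro-2,4-dimethoxy-6-methylbenzoyl)oxy]-2-hydroxy-6-methylbenzoate
Product: 14 methyl 4-[(3-chloro-2-hydroxy-4-methoxy-6-methylbenzoyl)oxy]-2-hydroxy-6-methylbenzoate (CNP0146021.0)
Conditions: BCl3 (3 equiv), CH2Cl2, −78 → 0 °C; aq work-up
Reagents that add atoms: none
Why: In this chelation-controlled Lewis-acid ether cleavage, BCl3 binds the depside carbonyl and the adjacent C2' methoxy oxygen in a six-membered chelate and chloride removes that methyl group only; the C4' ether, the methyl ester and the aryl ester lack this activation at low temperature, and the ring B salicylate merely consumes one equivalent of BCl3 as a borate that hydrolyses on work-up.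

## Compound list

1 | 2-chloro-1,3-dimethoxybenzene | COc1cccc(OC)c1Cl | starting material
2 | bis(pinacolato)diboron | CC1(C)OB(OC1(C)C)B1OC(C)(C)C(C)(C)O1 | starting material
3 | 2-(4-chloro-3,5-dimethoxyphenyl)-4,4,5,5-tetramethyl-1,3,2-dioxaborolane | COc1cc(B2OC(C)(C)C(C)(C)O2)cc(OC)c1Cl | intermediate
4 | 5-bromo-2-chloro-1,3-dimethoxybenzene | COc1cc(Br)cc(OC)c1Cl | intermediate
5 | methyllithium | [Li]C | starting material
6 | carbon dioxide | O=C=O | starting material
7 | (6-bromo-3-chloro-2,4-dimethoxyphenyl)lithium | [Li]c1c(Br)cc(OC)c(Cl)c1OC | intermediate
8 | 4-chloro-3,5-dimethoxybenzyne (4-chloro-3,5-dimethoxy-1,2-didehydrobenzene) | COC1=CC#CC(OC)=C1Cl | intermediate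
9 | (3-chloro-2,4-dimethoxy-6-methylphenyl)lithium | [Li]c1c(C)cc(OC)c(Cl)c1OC | intermediate
10 | 3-chloro-2,4-dimethoxy-6-methylbenzoic acid | COc1cc(C)c(C(=O)O)c(OC)c1Cl | intermediate
11 | methyl 2,4-dihydroxy-6-methylbenzoate (methyl orsellinate) | COC(=O)c1c(C)cc(O)cc1O | starting material
12 | 3-chloro-2,4-dimethoxy-6-methylbenzoic trifluoroacetic anhydride | COc1cc(C)c(C(=O)OC(=O)C(F)(F)F)c(OC)c1Cl | intermediate
13 | methyl 4-[(3-chloro-2,4-dimethoxy-6-methylbenzoyl)oxy]-2-hydroxy-6-methylbenzoate | COC(=O)c1c(C)cc(OC(=O)c2c(C)cc(OC)c(Cl)c2OC)cc1O | intermediate
14 | methyl 4-[(3-chloro-2-hydroxy-4-methoxy-6-methylbenzoyl)oxy]-2-hydroxy-6-methylbenzoate | COC(=O)c1c(C)cc(OC(=O)c2c(C)cc(OC)c(Cl)c2O)cc1O | target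

## Step count and risk

Total step count: 5. Longest linear sequence: 5 steps (1 → 3 → 4 → 10 → 13 → 14); 11 enters in step 4.

**Step 3 (key step).** Four processes could divert it:
- bromine–lithium exchange of 4 with 5, which leads to reduced or ipso-methylated material;
- addition of the amide or of 9 to the aryne 8, which leads to aminated or biaryl material;
- imperfect orientation of the addition of 5;
- attack of surplus 5 on the lithium carboxylate during the quench.

The fallback sets out from 4 and returns to the route at 10, giving up the aryne for stepwise substitution. Suzuki–Miyaura methylation of the C–Br bond with trimethylboroxine (Pd(PPh3)4, K2CO3, dioxane, 100 °C) should give 2-chloro-1,3-dimethoxy-5-methylbenzene F1, the hindered C–Cl bond being left alone. Vilsmeier–Haack formylation (POCl3, DMF) can only attack the two equivalent free positions, each ortho to one methoxy and para to the other, and should give 3-chloro-2,4-dimethoxy-6-methylbenzaldehyde F2. Pinnick oxidation (NaClO2, NaH2PO4, 2-methyl-2-butene, t-BuOH/H2O) then gives 10.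

**Step 4.** The acylium-type activation may lead to acylation at a ring carbon of the electron-rich 11, to partial reaction at the 2-hydroxyl, or to persistent trifluoroacetylation of the phenol. The fallback sets out from 10 and returns at 13, replacing acid-mediated activation by acylation of a phenoxide. Oxalyl chloride with catalytic DMF (CH2Cl2, 0 °C → rt) converts 10 into 3-chloro-2,4-dimethoxy-6-methylbenzoyl chloride F3. The chloride F3 is then added to 11 and K2CO3 in acetone. Under these conditions only the more acidic, non-chelated 4-hydroxyl is deprotonated and acylated, giving 13.

**Step 5.** The Lewis acid may fail to discriminate: cleavage of the depside ester or of the ring B methyl ester, loss of the C4' methyl group, or incomplete reaction because the ring B salicylate sequesters the reagent. The fallback sets out from 10 and returns at 14, moving the demethylation ahead of the coupling so that no depside is exposed to the Lewis acid. BCl3 (CH2Cl2, −78 → 0 °C) on 10 should remove only the methyl group ortho to the carboxyl and give 3-chloro-2-hydroxy-4-methoxy-6-methylbenzoic acid F4. Carbodiimide esterification of F4 with 11 (N,N'-dicyclohexylcarbodiimide, Et2O/toluene, rt) then gives 14 directly. The chelated ortho-hydroxyl of F4 is too weak a nucleophile to compete with the 4-hydroxyl of 11, and F4 is kept cold and free of base to avoid decarboxylation.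

## Further compounds

F1 | step 3 | 2-chloro-1,3-dimethoxy-5-methylbenzene | COc1cc(C)cc(OC)c1Cl
F2 | step 3 | 3-chloro-2,4-dimethoxy-6-methylbenzaldehyde | COc1cc(C)c(C=O)c(OC)c1Cl
F3 | step 4 | 3-chloro-2,4-dimethoxy-6-methylbenzoyl chloride | COc1cc(C)c(C(=O)Cl)c(OC)c1Cl
F4 | step 5 | 3-chloro-2-hydroxy-4-methoxy-6-methylbenzoic acid | COc1cc(C)c(C(=O)O)c(O)c1Cl
A1 | alternative 1 | methyl 4-(but-2-ynoyloxy)-2-[(tert-butyldimethylsilyl)oxy]-6-methylbenzoate | COC(=O)c1c(C)cc(OC(=O)C#CC)cc1O[Si](C)(C)C(C)(C)C
A2 | alternative 1 | 2-chloro-1,3-dimethoxy-1-(trimethylsilyloxy)buta-1,3-diene | COC(=C)C(Cl)=C(OC)O[Si](C)(C)C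
A3 | alternative 1 | methyl 2-[(tert-butyldimethylsilyl)oxy]-4-[(3-chloro-2-hydroxy-4-methoxy-6-methylbenzoyl)oxy]-6-methylbenzoate | COC(=O)c1c(C)cc(OC(=O)c2c(C)cc(OC)c(Cl)c2O)cc1O[Si](C)(C)C(C)(C)C
A4 | alternative 2 | 6-methyl-2-oxo-2H-pyran-4-yl 3-chloro-2,4-dimethoxy-6-methylbenzoate | CC1=CC(OC(=O)c2c(C)cc(OC)c(Cl)c2OC)=CC(=O)O1
A5 | alternative 2 | methyl 3-(4,4,5,5-tetramethyl-1,3,2-dioxaborolan-2-yl)prop-2-ynoate | COC(=O)C#CB1OC(C)(C)C(C)(C)O1
A6 | alternative 2 | methyl 4-[(3-chloro-2,4-dimethoxy-6-methylbenzoyl)oxy]-6-methyl-2-(4,4,5,5-tetramethyl-1,3,2-dioxaborolan-2-yl)benzoate | COC(=O)c1c(C)cc(OC(=O)c2c(C)cc(OC)c(Cl)c2OC)cc1B1OC(C)(C)C(C)(C)O1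
A7 | alternative 3 | 4-chloro-1-methoxy-1,3-bis(trimethylsilyloxy)buta-1,3-diene | COC(O[Si](C)(C)C)=CC(O[Si](C)(C)C)=CCl
A8 | alternative 3 | 4,4-dimethoxybut-3-en-2-one | CC(=O)C=C(OC)OC
A9 | alternative 3 | methyl 3-chloro-2-hydroxy-4-methoxy-6-methylbenzoate | COC(=O)c1c(C)cc(OC)c(Cl)c1O
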